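The flavonol is cut at C3–C4 and O1–C8a, so ring C is stitched between a ring B ketone and a ring A acyl donor. The plan exploits ring A: its oxygen-bearing carbons C5, C7 and C8a all lie ortho or para to the C4 carbonyl, and C5 and C8a are mirror images across the C4a–C7 line, so 2,4,6-trifluorobenzoyl chloride can carry a fluorine wherever an oxygen belongs. In one flask the enolate of an aryl ketone carrying α-OMOM (future O3), 3-OMOM and 4-OBn is C-acylated and the resulting diketonate expels one ortho fluoride, closing the pyranone. MOM marks the two sulfation sites; benzyl masks the three phenols.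

Key step: step 4

Assumption: the target is taken as the free bis(hydrogen sulfate) as drawn. Aryl hydrogen sulfates hydrolyse under their own acidity, so the sulfates are carried as triethylammonium salts and protonated only in the last, cold operation. For storage the solution would be neutralised to a dialkali salt. The target has no stereocentre, so no step has to set configuration.

Step 1
Reactants: 1 2-chloro-1-(3,4-dihydroxyphenyl)ethan-1-one
Product: 3 1-(3,4-dihydroxyphenyl)-2-hydroxyethan-1-one, via formate ester 2 (not isolated)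
Conditions: HCO2Na (3 equiv), HCO2H (0.5 equiv), H2O–1,4-dioxane, 90 °C, N2
Reagents that add atoms: sodium formate, [Na+].[O-]C=O
Why: SN2 displacement of the activated α-chloro ketone by formate and in situ hydrolysis of the labile formate ester 2 (formate-mediated halide-to-alcohol exchange) should deliver the ketol in a weakly acidic buffer that spares the catechol, the new oxygen coming from formate.

Step 2
Reactants: 3 1-(3,4-dihydroxyphenyl)-2-hydroxyethan-1-one; 4 benzyl bromide
Product: 5 1-[4-(benzyloxy)-3-hydroxyphenyl]-2-hydroxyethan-1-one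
Conditions: 4 (1.0 equiv), NaHCO3 (1.5 equiv), DMF, 40 °C, N2
Reagents that add atoms: benzyl bromide (4), BrCc1ccccc1
Why: Regioselective Williamson etherification: the 4-OH is conjugated with the para acyl group and is by far the most acidic hydroxyl, so bicarbonate ionises it alone and one equivalent of 4 leaves the 3-OH and the primary ketol OH free.

Step 3
Reactants: 5 1-[4-(benzyloxy)-3-hydroxyphenyl]-2-hydroxyethan-1-one
Product: 6 1-[4-(benzyloxy)-3-(methoxymethoxy)phenyl]-2-(methoxymethoxy)ethan-1-one
Conditions: MOMCl (3 equiv), iPr2NEt (4 equiv), CH2Cl2, 0 °C → rt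
Reagents that add atoms: chloromethyl methyl ether (MOMCl), COCCl
Why: Standard MOM acetal formation (O-alkylation under amine base) caps the phenol and the primary alcohol in one operation, which is possible because the α-oxygen is already in place, and the mild base does not enolise the ketone.

Step 4
Reactants: 6 1-[4-(benzyloxy)-3-(methoxymethoxy)phenyl]-2-(methoxymethoxy)ethan-1-one; 7 2,4,6-trifluorobenzoyl chloride
Product: 10 2-[4-(benzyloxy)-3-(methoxymethoxy)phenyl]-5,7-difluoro-3-(methoxymethoxy)-4H-chromen-4-one, via lithium enolate 8 (not isolated), via 2-alkoxy-1,3-diketone 9 (not isolated)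
Conditions: LiN(SiMe3)2 (2.3 equiv), THF, −78 °C; 7 (1.05 equiv), −78 → 0 °C; then DMPU, 60 °C
Reagents that add atoms: none
Why: LiN(SiMe3)2 converts 6 into the chelated Z-enolate 8, whose carbon attacks acid chloride 7 (Claisen-type C-acylation, C3–C4), and the second equivalent of base at once deprotonates the far more acidic diketone 9. On warming with DMPU the lithium chelate loosens, C3–C4 rotates, and the enolate oxygen on C2 adds to a fluorine-bearing ortho carbon to give a Meisenheimer anion delocalised into the C4 carbonyl; loss of fluoride as LiF forms O1–C8a (intramolecular SNAr). The closest known reaction type is the one-pot acylation/SNAr cyclisation of ketone enolates with 2-halobenzoyl chlorides that delivers chromones, flavones and 4-quinolones. The six-membered pyranone closes in a 6-endo-trig sense if the arene is read as the vinylogous acyl fluoride C8a=C4a–C4=O, the charge-accepting bond lying inside the new ring and fluoride departing from an exocyclic bond. No stereocentre is created, and the labile C3 centre of 9 disappears on enolisation. The step needs C- over O-acylation and a single cyclisation mode: any enol ester is itself an acyl donor that remaining enolate converts into 9, the two ortho fluorines are equivalent so only one chromone can arise, the para fluorine is out of intramolecular reach, and the hindered amide base does not attack C–F.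

Step 5
Reactants: 10 2-[4-(benzyloxy)-3-(methoxymethoxy)phenyl]-5,7-difluoro-3-(methoxymethoxy)-4H-chromen-4-one; 11 benzyl alcohol
Product: 14 5,7-bis(benzyloxy)-2-[4-(benzyloxy)-3-(methoxymethoxy)phenyl]-3-(methoxymethoxy)-4H-chromen-4-one, via sodium benzyloxide 12 (not isolated), via 7-benzyloxy-5-fluoro monoether 13 (not isolated)
Conditions: 11 (2.6 equiv), NaH (2.5 equiv), THF, 0 °C → rt until gas evolution ends; then 10 in DMF, 0 → 70 °C
Reagents that add atoms: benzyl alcohol (11), OCc1ccccc1
Why: Twofold intermolecular SNAr: C7–F (para) and C5–F (ortho) are both activated by the C4 carbonyl, the benzyloxy group that enters first (expected at the less hindered C7, though the order is immaterial) is meta to the remaining fluorine and so does not shut down its Meisenheimer pathway, the 3-alkoxy-2-aryl pyranone is a poor acceptor at C2, and MOM and benzyl ethers are inert to alkoxide.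

Step 6
Reactants: 14 5,7-bis(benzyloxy)-2-[4-(benzyloxy)-3-(methoxymethoxy)phenyl]-3-(methoxymethoxy)-4H-chromen-4-one
Product: 15 5,7-bis(benzyloxy)-2-[4-(benzyloxy)-3-hydroxyphenyl]-3-hydroxy-4H-chromen-4-one
Conditions: HCl (cat., about 0.3 M), MeOH–THF, 40 °C
Reagents that add atoms: none
Why: Acid-catalysed transacetalisation to methanol removes both MOM acetals, while the benzyl ethers, including the more acid-sensitive one at O5, tolerate dilute acid at this temperature.

Step 7
Reactants: 15 5,7-bis(benzyloxy)-2-[4-(benzyloxy)-3-hydroxyphenyl]-3-hydroxy-4H-chromen-4-one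
Product: 16 bis(triethylammonium) 4',5,7-tri-O-benzylquercetin 3,3'-bissulfate
Conditions: SO3·NEt3 (6 equiv), N,N-dimethylacetamide, 55 °C; silica, CH2Cl2–MeOH–Et3N
Reagents that add atoms: sulfur trioxide–triethylamine complex, CC[N+](CC)(CC)S(=O)(=O)[O-]
Why: O-sulfonation by SO3 transfer from an amine complex, the standard sulfation of phenols and flavonols, can only hit the two free hydroxyls, and because amine and SO3 both end up in the salt the product is an organic-soluble, chromatographable ion pair.

Step 8
Reactants: 16 bis(triethylammonium) 4',5,7-tri-O-benzylquercetin 3,3'-bissulfate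
Product: 18 quercetin 3,3'-bissulfate, via debenzylated bis(triethylammonium) salt 17 (not isolated)
Conditions: H2 (1 atm), Pd/C, MeOH–THF, rt; filter; sulfonic acid cation-exchange resin (H+ form), H2O–MeOH, 0–4 °C; lyophilise
Reagents that add atoms: none
Why: Catalytic hydrogenolysis of aryl benzyl ethers under neutral conditions leaves sulfate monoester anions and the C2=C3 bond of the flavonol untouched, and cold cation exchange then swaps triethylammonium for protons without giving the acid-labile sulfates time to hydrolyse.

Compound list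
1 | 2-chloro-1-(3,4-dihydroxyphenyl)ethan-1-one | O=C(CCl)c1ccc(O)c(O)c1 | starting material
2 | 2-(3,4-dihydroxyphenyl)-2-oxoethyl formate | O=COCC(=O)c1ccc(O)c(O)c1 | intermediate
3 | 1-(3,4-dihydroxyphenyl)-2-hydroxyethan-1-one | O=C(CO)c1ccc(O)c(O)c1 | intermediate
4 | benzyl bromide | BrCc1ccccc1 | starting material
5 | 1-[4-(benzyloxy)-3-hydroxyphenyl]-2-hydroxyethan-1-one | O=C(CO)c1ccc(OCc2ccccc2)c(O)c1 | intermediate
6 | 1-[4-(benzyloxy)-3-(methoxymethoxy)phenyl]-2-(methoxymethoxy)ethan-1-one | COCOCC(=O)c1ccc(OCc2ccccc2)c(OCOC)c1 | intermediate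
7 | 2,4,6-trifluorobenzoyl chloride | O=C(Cl)c1c(F)cc(F)cc1F | starting material
8 | lithium (Z)-1-[4-(benzyloxy)-3-(methoxymethoxy)phenyl]-2-(methoxymethoxy)ethen-1-olate | [Li+].[O-]/C(=C\OCOC)c1ccc(OCc2ccccc2)c(OCOC)c1 | intermediate
9 | 1-[4-(benzyloxy)-3-(methoxymethoxy)phenyl]-2-(methoxymethoxy)-3-(2,4,6-trifluorophenyl)propane-1,3-dione (in the flask as its lithium enolate; C2 racemic and labile) | COCOC(C(=O)c1ccc(OCc2ccccc2)c(OCOC)c1)C(=O)c1c(F)cc(F)cc1F | intermediate
10 | 2-[4-(benzyloxy)-3-(methoxymethoxy)phenyl]-5,7-difluoro-3-(methoxymethoxy)-4H-chromen-4-one | O=c1c(OCOC)c(-c2ccc(OCc3ccccc3)c(OCOC)c2)oc2cc(F)cc(F)c12 | intermediate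
11 | benzyl alcohol | OCc1ccccc1 | starting material
12 | sodium benzyloxide | [Na+].[O-]Cc1ccccc1 | intermediate
13 | 7-(benzyloxy)-2-[4-(benzyloxy)-3-(methoxymethoxy)phenyl]-5-fluoro-3-(methoxymethoxy)-4H-chromen-4-one | O=c1c(OCOC)c(-c2ccc(OCc3ccccc3)c(OCOC)c2)oc2cc(OCc3ccccc3)cc(F)c12 | intermediate
14 | 5,7-bis(benzyloxy)-2-[4-(benzyloxy)-3-(methoxymethoxy)phenyl]-3-(methoxymethoxy)-4H-chromen-4-one | O=c1c(OCOC)c(-c2ccc(OCc3ccccc3)c(OCOC)c2)oc2cc(OCc3ccccc3)cc(OCc3ccccc3)c12 | intermediate
15 | 5,7-bis(benzyloxy)-2-[4-(benzyloxy)-3-hydroxyphenyl]-3-hydroxy-4H-chromen-4-one (4',5,7-tri-O-benzylquercetin) | O=c1c(O)c(-c2ccc(OCc3ccccc3)c(O)c2)oc2cc(OCc3ccccc3)cc(OCc3ccccc3)c12 | intermediate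
16 | bis(triethylammonium) 4',5,7-tri-O-benzylquercetin 3,3'-bissulfate | O=c1c(OS(=O)(=O)[O-])c(-c2ccc(OCc3ccccc3)c(OS(=O)(=O)[O-])c2)oc2cc(OCc3ccccc3)cc(OCc3ccccc3)c12.CC[NH+](CC)CC.CC[NH+](CC)CC | intermediate
17 | bis(triethylammonium) quercetin 3,3'-bissulfate | O=c1c(OS(=O)(=O)[O-])c(-c2ccc(O)c(OS(=O)(=O)[O-])c2)oc2cc(O)cc(O)c12.CC[NH+](CC)CC.CC[NH+](CC)CC | intermediate
18 | quercetin 3,3'-bissulfate (free acid) | O=c1c(OS(=O)(=O)O)c(-c2ccc(O)c(OS(=O)(=O)O)c2)oc2cc(O)cc(O)c12 | target

Total step count: 8. Longest linear sequence: 8 steps (1 → 18).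

Steps most likely to fail

Step 4. What may go wrong: acylation on oxygen instead of carbon, consumption of the acid chloride by the excess amide base, or stalling at the tightly chelated lithium diketonate before ring closure. Fallback (sets out from 6, comes back at 10): the C3–C4 bond is made by an aldol addition instead of an acylation. Enolate 8 (LiN(SiMe3)2, THF, −78 °C) is added to commercial 2,4,6-trifluorobenzaldehyde (O=Cc1c(F)cc(F)cc1F). This should give the β-hydroxy ketone F1 as a diastereomer mixture whose stereocentres are erased later. Dess–Martin periodinane (CH2Cl2, NaHCO3, rt) oxidises it to diketone 9, now isolated. K2CO3 in DMF at 60–80 °C then closes the ring to 10 through the less tightly paired potassium enolate.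

Step 5. What may go wrong: stalling after the first displacement, or opening of the pyranone on prolonged exposure to hot alkoxide. Fallback (sets out from 13, comes back at 14): the second oxygen is brought in by a weakly basic hydroxide surrogate and benzylated afterwards. Monoether 13 is isolated after treating 10 with one equivalent of 12 at 0 °C. Acetohydroxamic acid and K2CO3 in DMSO at 80 °C displace the C5 fluoride through the α-effect oxygen to give the O-aryl acetohydroxamate F2. This fragments in the same flask in a Lossen-type manner to the chelated 5-hydroxyflavone F3. Benzyl bromide 4 with K2CO3 in DMF at 70 °C then gives 14.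

Step 7. What may go wrong: incomplete sulfation of the hydrogen-bonded 3-hydroxyl, or loss of sulfate while the ionic product is purified. Fallback (sets out from 15, comes back at 18): the sulfates are introduced as neutral protected diesters. 2,2,2-Trichloroethyl chlorosulfate (ClS(=O)(=O)OCC(Cl)(Cl)Cl), Et3N and DMAP in THF convert 15 into the bis(trichloroethyl sulfate) F4, which can be chromatographed like any neutral compound. Pd/C with HCO2NH4 in MeOH then removes the trichloroethyl and benzyl groups in one transfer hydrogenolysis to give diammonium quercetin 3,3'-bissulfate F5. The cold H+ resin treatment of step 8 gives 18.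

Further compounds
F1 | step 4 | 1-[4-(benzyloxy)-3-(methoxymethoxy)phenyl]-3-hydroxy-2-(methoxymethoxy)-3-(2,4,6-trifluorophenyl)propan-1-one (racemic diastereomer mixture) | COCOC(C(=O)c1ccc(OCc2ccccc2)c(OCOC)c1)C(O)c1c(F)cc(F)cc1F
F2 | step 5 | N-({7-(benzyloxy)-2-[4-(benzyloxy)-3-(methoxymethoxy)phenyl]-3-(methoxymethoxy)-4-oxo-4H-chromen-5-yl}oxy)acetamide | O=c1c(OCOC)c(-c2ccc(OCc3ccccc3)c(OCOC)c2)oc2cc(OCc3ccccc3)cc(ONC(C)=O)c12
F3 | step 5 | 7-(benzyloxy)-2-[4-(benzyloxy)-3-(methoxymethoxy)phenyl]-5-hydroxy-3-(methoxymethoxy)-4H-chromen-4-one | O=c1c(OCOC)c(-c2ccc(OCc3ccccc3)c(OCOC)c2)oc2cc(OCc3ccccc3)cc(O)c12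
F4 | step 7 | 4',5,7-tri-O-benzylquercetin 3,3'-bis(2,2,2-trichloroethyl sulfate) | O=c1c(OS(=O)(=O)OCC(Cl)(Cl)Cl)c(-c2ccc(OCc3ccccc3)c(OS(=O)(=O)OCC(Cl)(Cl)Cl)c2)oc2cc(OCc3ccccc3)cc(OCc3ccccc3)c12
F5 | step 7 | diammonium quercetin 3,3'-bissulfate | O=c1c(OS(=O)(=O)[O-])c(-c2ccc(O)c(OS(=O)(=O)[O-])c2)oc2cc(O)cc(O)c12.[NH4+].[NH4+]
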